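## The problem

The target is a C36 hydroquinone bis-sulfate in which two trans-decalins are joined by an ethylene bridge. The left decalin is numbered as a drimane (ring A = C1–C5/C10, ring B = C5–C10, C11 = benzylic carbon); the right decalin carries primed labdane-type numbers, C11' and C12' being the bridge from C9' to C4. The eight stereocentres fall into two sets of four (C4, C5, C9, C10 and C5', C8', C9', C10') that the flexible bridge insulates from each other, so each decalin must be made in its own absolute sense. The right set is that of sclareolide except at C8', where the hydroxyl is axial (β) and the methyl equatorial. The left set is contiguous and can be relayed in one folding event. Its hard point is quaternary C4 (methyl equatorial, bridge axial and syn to the axial C10 methyl), next to the trans C5/C10 fusion, the equatorial arylmethyl group on C9 and a C7=C8 alkene that must not move to C8=C9. The groups that will not survive rough treatment are the aryl O-sulfates (acid- and heat-labile, last step only), the hydroquinone (air-sensitive, carried as its dimethyl ether), the tertiary axial C8' alcohol (ionises with acid and is a nucleophile five atoms from C4) and the trisubstituted alkene. The enabling feature is that C4 with its axial bridge, the trans-fused C5/C10, the equatorial C9 substituent and an sp2 C8 are together the imprint of a chair–chair cation–olefin cascade. In it a Z-trisubstituted C3–C4 oxirane is opened anti at C4 by a C5=C10 alkene and the C10 cation is taken by C9 of an enol ether on C8; the price is an oxygen at C3 that has to be removed.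

## Retrosynthesis

**Sulfates and hydroquinone (33 ⇒ 32 ⇒ 30 ⇒ 29).** The S–O bonds are cut first, because no earlier intermediate tolerates them. The hydroquinone 32 is traced through quinone 31 to the dimethyl ether 30, and the C8' alcohol to its triethylsilyl ether 29. Methyl ethers are preferred to benzyl ethers, whose hydrogenolysis would endanger C7=C8, and they come free with aldehyde 21. The forward steps must spare the alkene and leave the hindered tertiary alcohol unsulfated.

**C8 methyl and C7=C8 (29 ⇒ 28 ⇒ 26).** The C8–CH3 bond is cut to enol triflate 28, made from ketone 26. Methyl addition and dehydration, or methylenation and isomerisation, would give mixtures with the C8=C9 and exocyclic alkenes. A kinetic enolate can only form towards C7, since H-9 is tertiary and flanked by quaternary C10. The forward reaction asks for regioselective enolisation and a methyl cross-coupling on a hindered triflate.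

**C3 oxygen (26 ⇒ 25 ⇒ 24).** The C3–O bond is restored. This costs two steps, accepted because the C3 oxygen is what programmes C4. Radical deoxygenation of a hindered equatorial 3-hydroxyl next to a quaternary carbon is routine in terpenoids and tolerates the ketone.

**Key disconnection (24 ⇒ 23).** C4–C5 and C9–C10 are cut together, opening both left rings to the epoxy diene enol silane 23. Annulation routes to a decalin give no handle on a C4 centre bearing a long axial chain. A cascade started at an alkene or allylic alcohol would give neither absolute control nor a geometric lever at C4. Precursor 23 keeps only the two oxirane stereocentres on the left. The forward reaction must turn Z-oxirane geometry into the axial bridge, and E-alkene and Z-enol silane geometry into C5, C10 and C9.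

**Enol silane, enone, keto phosphonate (23 ⇒ 22 ⇒ 20 + 21; 20 ⇒ 17 + 18).** The Si–O and C11–H bonds are cut to enone 22, which fixes both the regiochemistry and the Z geometry of the enol silane; silylation of a saturated ketone would give neither. The C9=C11 bond is cut to aldehyde 21 and keto phosphonate 20, and C6–C7 to allylic bromide 17 and phosphonate 18. This keeps the ketone out of all earlier organometallic steps.

**Oxirane (17 ⇒ 15 ⇒ 14 ⇒ 13).** Bromide 17 comes from alcohol 15 and acetate 14; the oxirane is traced to Z-alkene 13. An oxirane made from a Z-2-methylallylic alcohol by hydroxyl-directed epoxidation was weighed first. It would leave the right decalin to be attached at C11'–C12' by displacement at a neopentyl carbon beside the oxirane with a hindered C11' nucleophile. Epoxidising the finished alkene avoids this. It asks for a reagent-controlled oxygen transfer that tells C3=C4 from C5=C10 without a hydroxyl handle; the allylic acetate of 13 deactivates C5=C10.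

**Bridge (13 ⇒ 6 + 10).** The sp2–sp3 bond C4–C12' is cut. Both bridge carbons then come with the sclareolide skeleton. The bond is made at an unhindered primary carbon by cross-coupling, before C4 is quaternary. Z-vinyl iodide 10 carries the geometry, and the coupling must retain it.

**Left chain (10 ⇒ 9 ⇒ 8 ⇒ 7).** The C3=C4 bond is cut to aldehyde 9, obtained by cleaving the terminal alkene of geranyl acetate 7 through epoxide 8. Compound 7 supplies C1–C3, C5, C6, C10 and its methyl, with the E alkene C5=C10 and the C6 oxygen in place.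

**Right decalin (6 ⇒ 5 ⇒ 3 ⇒ 2 ⇒ 1).** Iodide 6 is traced through alcohol 5 and diol 3 to 8-epi-sclareolide 2 and (+)-sclareolide 1. The chiral pool gives C5', C9' and C10' directly, and C8' by thermodynamic epimerisation of the lactone. The tertiary oxygen is silylated before C12' is activated, so that it cannot close a tetrahydrofuran.

## Roads not taken

**Alternative 1:** The cut is the C3–C4 bond of ring A, with C4 made quaternary by alkylation. In the forward step the extended enolate of the iodo cyano enone A2 alkylates its own primary iodide at C4 and gives the bicyclic Δ5-7-ketone A1 with the nitrile axial.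
- Merits: alkylation of a nitrile-stabilised anion is a dependable way to the C4 arrangement needed here, the nitrile carbon being the future C12'. No C3 oxygen is introduced, so the two deoxygenation steps of the chosen plan fall away. The chemistry is ionic, robust and free of a sensitive polyene.
- Weak points: A1 holds only C4 and C10. C5 (reduction of the enone to the trans fusion), the C8 methyl with C7=C8 and the C9 arylmethyl group must all follow by substrate control. The carbonyl sits on C7, one carbon away from where functionality is needed. The bridge must still be forged from a neopentyl axial nitrile towards hindered C9' or C11'. A2 needs its own asymmetric entry to C10.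
- Comparison: alternative 1 is better on the C3 question and on robustness. The chosen plan sets against it that one step closes both rings and sets four stereocentres with the right decalin already attached, and that the bridge is made on an sp2 carbon before C4 is crowded.

**Alternative 2:** The cut goes through three C–C bonds of the arene. In the forward step the terminal alkyne A4 and the zerovalent chromium carbene complex A5 combine with one carbonyl ligand of A5 and close the ring as the 2-terpenyl-4-methoxyphenol A3.
- Merits: no electron-rich arene is present during cationic or organometallic steps. The regiochemistry is right (alkyne substituent ortho to the new hydroxyl, methoxy para). Only one methyl ether remains to be removed.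
- Weak points: the cut concerns the periphery. A4 already contains all eight stereocentres, so the real problem is only moved. A propargyl group on C9 would have to be carried through the construction of the left decalin, where an alkyne is itself a π-nucleophile towards cations. Stoichiometric chromium is used next to a free tertiary alcohol, and A3 still needs the same oxidation, reduction and sulfation.
- Comparison: for the arene as such this road is as good as the chosen one, and better if the dimethoxyarene interfered with the Lewis acid. The chosen plan sets against it that the arene costs one olefination with aldehyde 21, and that it can reach the C8 cation only through a strained five-membered closure onto an oxocarbenium ion that loses silicon first.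

**Alternative 3:** The cuts are C4'–C5' and C9'–C10' of the right decalin. In the forward step the terminal (S)-epoxy diene enol silane A7, hung on the finished left decalin, is opened by the same aluminium Lewis acid and folds to the bis-decalin 3'-hydroxy-8'-ketone A6.
- Merits: a terminal gem-dimethyl oxirane is the best-precedented initiator and is easy to make enantioselectively. No right-hand oxygen nucleophile is present during the cascade. Methyl addition to the C8' ketone from the equatorial side would give the axial 8'-alcohol directly, without an epimerisation step.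
- Weak points: the cascade is spent on the decalin that the chiral pool provides in four steps. The left decalin with quaternary C4 must be made first by other means, so the hardest centre is untouched by the key step. The C3' oxygen must be removed as well. The terminating enol silane carbon carries the whole left decalin, and methyl addition to a hindered, enolisable ketone is uncertain.
- Comparison: the cyclization of A7 is probably the more reliable event, and in that respect this road is better. The chosen plan sets against it that the cascade is used where no chiral-pool answer exists, and that it is shorter overall.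

Key step: step 15

Remarks on the chemistry:
- The two aryl sulfates of the target formula are taken as free hydrogen sulfates; the compound would be handled as its bis(pyridinium) or disodium salt, and the compound list gives the neutral acid form.
- Geranyl acetate is taken as the pure 2E isomer.
- Abbreviations in names: DecOSi = (1R,2S,4aS,8aS)-2,5,5,8a-tetramethyl-2-(triethylsilyloxy)decahydronaphthalen-1-yl (the silylated right decalin, bonded through C9'); DecOH = the same group with a free 2-hydroxyl.

## Route

Step 1
Reactants: 1 (+)-sclareolide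
Product: 2 8-epi-sclareolide (cis-fused γ-lactone, lactone oxygen β on C8')
Conditions: conc. H2SO4, HCO2H, rt
Reagents that add atoms: none
Why: Acid-mediated epimerisation: reversible alkyl–oxygen ionisation at tertiary C8' lets the carboxyl group re-close on the β face, and the cis-fused lactone is the thermodynamic isomer; C5', C9' and C10' are untouched.

Step 2
Reactants: 2 8-epi-sclareolide
Product: 3 (1R,2S,4aS,8aS)-1-(2-hydroxyethyl)-2,5,5,8a-tetramethyldecahydronaphthalen-2-ol
Conditions: LiAlH4, THF, 0 °C → rt
Reagents that add atoms: none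
Why: Hydride reduction of a lactone to the 1,4-diol; no stereocentre is involved.

Step 3
Reactants: 3 the 8-epi diol
Product: 5 2-DecOSi-ethanol, via bis(triethylsilyl) ether 4 (not isolated)
Conditions: Et3SiOTf (2.5 equiv), 2,6-lutidine, CH2Cl2, −78 → 0 °C; then MeOH, pyridinium p-toluenesulfonate (cat.), 0 °C
Reagents that add atoms: triethylsilyl trifluoromethanesulfonate, CC[Si](CC)(CC)OS(=O)(=O)C(F)(F)F
Why: The silyl triflate silylates even the axial tertiary alcohol, and mild acid methanolysis then removes the unhindered primary silyl ether far faster than the tertiary one; O8' is thus masked before C12' is activated, which prevents closure of the tetrahydrofuran.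

Step 4
Reactants: 5 2-DecOSi-ethanol
Product: 6 2-DecOSi-ethyl iodide
Conditions: I2, PPh3, imidazole, CH2Cl2, 0 °C → rt
Reagents that add atoms: iodine, II
Why: Appel-type iodination of an unhindered primary alcohol under near-neutral conditions that leave the tertiary silyl ether alone.

Step 5
Reactants: 7 geranyl acetate
Product: 8 (±)-6,7-epoxygeranyl acetate
Conditions: mCPBA, NaHCO3, CH2Cl2, 0 °C
Reagents that add atoms: 3-chloroperoxybenzoic acid, OC(=O)c1cccc(Cl)c1 with O inserted as O=C(OO)c1cccc(Cl)c1
Why: Peracid epoxidation is selective for the distal alkene because the allylic acetate deactivates C2=C3; the new stereocentre is destroyed in step 6.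

Step 6
Reactants: 8 (±)-6,7-epoxygeranyl acetate
Product: 9 (2E)-3-methyl-6-oxohex-2-en-1-yl acetate
Conditions: H5IO6, THF–H2O, 0 °C
Reagents that add atoms: none
Why: Periodic acid hydrolyses the oxirane and cleaves the resulting glycol in one operation, releasing the aldehyde (future C3) and acetone; the E alkene and the acetate are unaffected.

Step 7
Reactants: 9 (2E)-3-methyl-6-oxohex-2-en-1-yl acetate
Product: 10 (2E,6Z)-7-iodo-3-methylocta-2,6-dien-1-yl acetate
Conditions: [Ph3PEt]I, n-BuLi, THF, rt; I2, −78 °C; NaN(SiMe3)2, −20 °C; then 9, −78 °C → rt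
Reagents that add atoms: ethyltriphenylphosphonium iodide, CC[P+](c1ccccc1)(c1ccccc1)c1ccccc1.[I-]; iodine, II
Why: Zhao olefination: the α-iodoethylidene ylide, a non-stabilised ylide, gives the Z-2-iodoalkene (iodine cis to the chain) under kinetic control, and the aldehyde reacts at −78 °C far faster than the acetate.

Step 8
Reactants: 6 2-DecOSi-ethyl iodide; 10 (2E,6Z)-7-iodo-3-methylocta-2,6-dien-1-yl acetate
Product: 13 (2E,6Z)-3,7-dimethyl-9-DecOSi-nona-2,6-dien-1-yl acetate, via alkyllithium 11 (not isolated), via lithium methoxyborate 12 (not isolated)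
Conditions: 6, t-BuLi (2.1 equiv), Et2O, −78 °C; 9-methoxy-9-borabicyclo[3.3.1]nonane, THF, −78 °C → rt; then 10, Pd(dppf)Cl2 (5 mol%), AsPh3, K3PO4 (aq.), DMF, rt
Reagents that add atoms: none
Why: B-alkyl Suzuki–Miyaura coupling: the primary alkyl borate transfers its alkyl group to the vinylpalladium species with retention of alkene geometry, so the C12' bridge takes the place of iodine cis to C2; oxidative addition to the vinyl iodide is much faster than ionisation of the allylic acetate.

Step 9
Reactants: 13 the E,Z-diene acetate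
Product: 14 (2E)-3-methyl-5-[(2S,3R)-3-methyl-3-(2-DecOSi-ethyl)oxiran-2-yl]pent-2-en-1-yl acetate
Conditions: 1,2:4,5-di-O-isopropylidene-β-L-erythro-2,3-hexodiulo-2,6-pyranose (30 mol%, from L-sorbose), 2KHSO5·KHSO4·K2SO4, K2CO3, Bu4NHSO4, MeCN–CH2(OMe)2–aq. Na2B4O7/Na2EDTA, 0 °C
Reagents that add atoms: potassium peroxymonosulfate, [K+].[O-]S(=O)(=O)OO
Why: Shi epoxidation: the chiral dioxirane attacks the electron-rich C3=C4 alkene and leaves the acetate-deactivated C5=C10 alone. The D-fructose-derived ketone gives the (R) configuration at the CH carbon of trisubstituted alkenes, so its enantiomer is used to make C3 (S); syn delivery then makes C4 (R) with the bridge cis to C2, and any minor epoxide diastereomer is removed by chromatography.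

Step 10
Reactants: 14 the epoxy acetate
Product: 15 (2E)-3-methyl-5-[(2S,3R)-3-methyl-3-(2-DecOSi-ethyl)oxiran-2-yl]pent-2-en-1-ol
Conditions: K2CO3, MeOH, 0 °C → rt
Reagents that add atoms: none
Why: Base-catalysed transesterification; the trisubstituted oxirane and the tertiary silyl ether are stable to methanolic carbonate.

Step 11
Reactants: 15 the epoxy allylic alcohol
Product: 17 (2S,3R)-2-[(3E)-5-bromo-3-methylpent-3-en-1-yl]-3-methyl-3-(2-DecOSi-ethyl)oxirane, via allylic mesylate 16 (not isolated)
Conditions: MsCl, Et3N, THF, −40 °C; then LiBr, THF, 0 °C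
Reagents that add atoms: lithium bromide, [Li+].[Br-]
Why: Mesylation and in-situ bromide displacement is the standard non-acidic route to allylic bromides that carry an oxirane; the displacement is SN2 at the primary carbon and keeps the E geometry.

Step 12
Reactants: 17 the epoxy allylic bromide; 18 dimethyl (2-oxopropyl)phosphonate
Product: 20 dimethyl {(5E)-6-methyl-8-[(2S,3R)-3-methyl-3-(2-DecOSi-ethyl)oxiran-2-yl]-2-oxooct-5-en-1-yl}phosphonate, via phosphonate dianion 19 (not isolated)
Conditions: 18 (2 equiv), NaH, THF, 0 °C; n-BuLi, 0 °C; then 17, 0 °C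
Reagents that add atoms: none
Why: γ-Alkylation of a β-keto phosphonate dianion: the more reactive terminal carbanion displaces the allylic bromide and forms C6–C7; the hindered oxirane is inert at 0 °C.

Step 13
Reactants: 20 the β-keto phosphonate; 21 2,5-dimethoxybenzaldehyde
Product: 22 (1E,6E)-1-(2,5-dimethoxyphenyl)-7-methyl-9-[(2S,3R)-3-methyl-3-(2-DecOSi-ethyl)oxiran-2-yl]nona-1,6-dien-3-one
Conditions: Ba(OH)2·8H2O, THF–H2O (40:1), rt
Reagents that add atoms: none
Why: Horner–Wadsworth–Emmons olefination of a stabilised phosphonate with an aryl aldehyde gives the E enone under mild base that spares oxirane and silyl ether.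

Step 14
Reactants: 22 the aryl enone
Product: 23 tert-butyl{[(2Z,6E)-1-(2,5-dimethoxyphenyl)-7-methyl-9-[(2S,3R)-3-methyl-3-(2-DecOSi-ethyl)oxiran-2-yl]nona-2,6-dien-3-yl]oxy}dimethylsilane
Conditions: tBuMe2SiH, Pt2[(CH2=CHSiMe2)2O]3 (1 mol%, zerovalent platinum), toluene, 60 °C
Reagents that add atoms: tert-butyldimethylsilane, C[SiH](C)C(C)(C)C
Why: Metal-catalysed 1,4-hydrosilylation of an enone: hydrogen goes to C11 and silicon to oxygen through the s-cis enone, which fixes the enol silane at C8=C9 and gives the Z isomer (arylmethyl trans to C7); the trisubstituted alkene and the oxirane do not react.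

Step 15
Reactants: 23 the Z-epoxy diene enol silane
Product: 24 left trans-decalin ketol (drimane numbering): 3β-OH, 4α-CH3, 4β-(2-DecOSi-ethyl), 5α-H, 8-oxo, 9β-(2,5-dimethoxybenzyl), 10β-CH3
Conditions: MeAlCl2 (2–3 equiv), CH2Cl2, −94 °C; then Et3N, MeOH–H2O, −94 °C → rt
Reagents that add atoms: none
Why: Epoxide-initiated cation–olefin bicyclization of the kind established for polyprenoid oxiranes with silyl enol ether termination: MeAlCl2 binds the oxirane oxygen, the tertiary C4–O bond stretches and C5 of the E-alkene attacks C4 anti to oxygen in a concerted opening. Ring A (C1–C5, C10) closes 6-endo on the C5=C10 alkene through a chair and leaves the tertiary C10 cation. Ring B (C5–C10) closes 6-endo when C9 of the Z-enol silane takes that cation through a second chair, and the silyl oxocarbenium ion gives up tBuMe2Si to chloride to leave the C8 ketone. C3 keeps the (S) C–O bond of the oxirane and becomes the equatorial 3β-alcohol, which fixes the absolute sense of the whole fold. C4 is inverted, so the oxirane substituent cis to C2 (the C12' bridge) ends axial (β) and the methyl equatorial (α). The E geometry of C5=C10 sets H-5 α and the C10 methyl β (trans fusion), and the Z-enol silane (C11 trans to C7) sets the arylmethyl group equatorial (β) on C9, which is also the thermodynamic epimer next to the ketone. The cyclization has to outrun a 1,2-hydride shift at C4 and capture of C4 by the 8'-oxygen; the low temperature, a nucleophilic trisubstituted alkene five atoms away and the bulky Et3Si group on the hindered oxygen are meant to secure this, while 6-endo closure is secured at both alkenes by the tertiary C10 and the oxygen-stabilised C8 cations.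

Step 16
Reactants: 24 the ketol
Product: 25 the 3β-O-phenoxythiocarbonyl derivative of 24
Conditions: PhOC(S)Cl, pyridine, 4-(dimethylamino)pyridine (cat.), CH2Cl2, rt
Reagents that add atoms: O-phenyl chlorothionoformate, S=C(Cl)Oc1ccccc1
Why: Acylation of the only free hydroxyl under non-enolising conditions prepares the Barton–McCombie deoxygenation; an alkoxide-based xanthate synthesis is avoided because of the ketone.

Step 17
Reactants: 25 the thionocarbonate
Product: 26 the 3-deoxy ketone (4α-CH3, 4β-(2-DecOSi-ethyl), 5α-H, 8-oxo, 9β-(2,5-dimethoxybenzyl), 10β-CH3)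
Conditions: Bu3SnH, 2,2'-azobis(isobutyronitrile) (cat.), toluene, 100 °C
Reagents that add atoms: none
Why: Barton–McCombie radical deoxygenation of a secondary thionocarbonate; the C3 radical is reduced by the stannane, and C4 and the other stereocentres are not involved.

Step 18
Reactants: 26 the 8-ketone
Product: 28 the 8-trifluoromethanesulfonyloxy-7-ene (enol triflate of 26 towards C7), via potassium enolate 27 (not isolated)
Conditions: KN(SiMe3)2, THF, −78 °C; then PhNTf2, −78 → 0 °C
Reagents that add atoms: N-phenylbis(trifluoromethanesulfonimide), O=S(=O)(N(c1ccccc1)S(=O)(=O)C(F)(F)F)C(F)(F)F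
Why: Kinetic deprotonation takes the accessible C7 methylene and not the tertiary H-9 shielded by C10 and the arylmethyl group, so the enolate and its triflate place the double bond at C7=C8 and leave C9 intact.

Step 19
Reactants: 28 the enol triflate
Product: 29 the 8-methyl-7-ene (4β-(2-DecOSi-ethyl), 9β-(2,5-dimethoxybenzyl))
Conditions: MeZnCl, Pd(PPh3)4 (5 mol%, zerovalent palladium), THF, 50 °C
Reagents that add atoms: methylzinc chloride, C[Zn]Cl
Why: Negishi cross-coupling of an enol triflate with a methylzinc reagent replaces the triflate by methyl without moving the double bond.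

Step 20
Reactants: 29 the silyl ether
Product: 30 the tertiary alcohol (4β-(2-DecOH-ethyl), 9β-(2,5-dimethoxybenzyl), 8-methyl-7-ene)
Conditions: Bu4NF, THF, 45 °C
Reagents that add atoms: none
Why: Fluoride cleavage of the triethylsilyl ether under basic conditions that cannot ionise the tertiary alcohol or isomerise the alkene.

Step 21
Reactants: 30 the dimethyl ether
Product: 32 the hydroquinone (2-substituted benzene-1,4-diol), via quinone 31 (not isolated)
Conditions: (NH4)2Ce(NO3)6 (tetravalent cerium), MeCN–H2O, 0 °C; extract, then Na2S2O4, EtOAc–H2O, rt, under N2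
Reagents that add atoms: water, O
Why: Oxidative demethylation of a 1,4-dimethoxyarene to the quinone, which isolated trisubstituted alkenes tolerate, followed by dithionite reduction; the air-sensitive hydroquinone is taken on directly.

Step 22
Reactants: 32 the hydroquinone
Product: 33 the target, bis(hydrogen sulfate) of 32
Conditions: SO3·pyridine (excess), pyridine, rt; aqueous work-up, reversed-phase chromatography
Reagents that add atoms: sulfur trioxide–pyridine complex, [O-]S(=O)(=O)[n+]1ccccc1
Why: O-Sulfation of both phenols with the pyridine complex of SO3; the axial tertiary 8'-hydroxyl is too hindered to react at room temperature, and the basic medium protects the alkene.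

## Compound list

1 | (+)-sclareolide | O=C1C[C@@H]2[C@@]3(C)CCCC(C)(C)[C@@H]3CC[C@@]2(C)O1 | starting material
2 | 8-epi-sclareolide | O=C1C[C@@H]2[C@@]3(C)CCCC(C)(C)[C@@H]3CC[C@]2(C)O1 | intermediate
3 | (1R,2S,4aS,8aS)-1-(2-hydroxyethyl)-2,5,5,8a-tetramethyldecahydronaphthalen-2-ol | OCC[C@@H]1[C@@]2(C)CCCC(C)(C)[C@@H]2CC[C@]1(C)O | intermediate
4 | bis(triethylsilyl) ether of 3 | CC[Si](CC)(CC)OCC[C@@H]1[C@@]2(C)CCCC(C)(C)[C@@H]2CC[C@]1(C)O[Si](CC)(CC)CC | intermediate
5 | 2-DecOSi-ethanol | OCC[C@@H]1[C@@]2(C)CCCC(C)(C)[C@@H]2CC[C@]1(C)O[Si](CC)(CC)CC | intermediate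
6 | 2-DecOSi-ethyl iodide | ICC[C@@H]1[C@@]2(C)CCCC(C)(C)[C@@H]2CC[C@]1(C)O[Si](CC)(CC)CC | intermediate
7 | geranyl acetate | CC(=O)OC/C=C(C)/CCC=C(C)C | starting material
8 | (±)-6,7-epoxygeranyl acetate | CC(=O)OC/C=C(C)/CCC1OC1(C)C | intermediate
9 | (2E)-3-methyl-6-oxohex-2-en-1-yl acetate | CC(=O)OC/C=C(C)/CCC=O | intermediate
10 | (2E,6Z)-7-iodo-3-methylocta-2,6-dien-1-yl acetate | CC(=O)OC/C=C(C)/CC/C=C(C)\I | intermediate
11 | 2-DecOSi-ethyllithium | [Li]CC[C@@H]1[C@@]2(C)CCCC(C)(C)[C@@H]2CC[C@]1(C)O[Si](CC)(CC)CC | intermediate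
12 | lithium B-methoxy-B-(2-DecOSi-ethyl)-9-borabicyclo[3.3.1]nonan-9-uide | [Li+].CO[B-]1(CC[C@@H]4[C@@]5(C)CCCC(C)(C)[C@@H]5CC[C@]4(C)O[Si](CC)(CC)CC)C2CCCC1CCC2 | intermediate
13 | (2E,6Z)-3,7-dimethyl-9-DecOSi-nona-2,6-dien-1-yl acetate | CC(=O)OC/C=C(C)/CC/C=C(C)\CC[C@@H]1[C@@]2(C)CCCC(C)(C)[C@@H]2CC[C@]1(C)O[Si](CC)(CC)CC | intermediate
14 | (2E)-3-methyl-5-[(2S,3R)-3-methyl-3-(2-DecOSi-ethyl)oxiran-2-yl]pent-2-en-1-yl acetate | CC(=O)OC/C=C(C)/CC[C@@H]1O[C@]1(C)CC[C@@H]2[C@@]3(C)CCCC(C)(C)[C@@H]3CC[C@]2(C)O[Si](CC)(CC)CC | intermediate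
15 | (2E)-3-methyl-5-[(2S,3R)-3-methyl-3-(2-DecOSi-ethyl)oxiran-2-yl]pent-2-en-1-ol | OC/C=C(C)/CC[C@@H]1O[C@]1(C)CC[C@@H]2[C@@]3(C)CCCC(C)(C)[C@@H]3CC[C@]2(C)O[Si](CC)(CC)CC | intermediate
16 | methanesulfonate of 15 | CS(=O)(=O)OC/C=C(C)/CC[C@@H]1O[C@]1(C)CC[C@@H]2[C@@]3(C)CCCC(C)(C)[C@@H]3CC[C@]2(C)O[Si](CC)(CC)CC | intermediate
17 | (2S,3R)-2-[(3E)-5-bromo-3-methylpent-3-en-1-yl]-3-methyl-3-(2-DecOSi-ethyl)oxirane | BrC/C=C(C)/CC[C@@H]1O[C@]1(C)CC[C@@H]2[C@@]3(C)CCCC(C)(C)[C@@H]3CC[C@]2(C)O[Si](CC)(CC)CC | intermediate
18 | dimethyl (2-oxopropyl)phosphonate | COP(=O)(OC)CC(C)=O | starting material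
19 | sodium lithium dianion of 18 | [Na+].[Li+].COP(=O)(OC)[CH-]C(=O)[CH2-] | intermediate
20 | dimethyl {(5E)-6-methyl-8-[(2S,3R)-3-methyl-3-(2-DecOSi-ethyl)oxiran-2-yl]-2-oxooct-5-en-1-yl}phosphonate | COP(=O)(OC)CC(=O)CC/C=C(C)/CC[C@@H]1O[C@]1(C)CC[C@@H]2[C@@]3(C)CCCC(C)(C)[C@@H]3CC[C@]2(C)O[Si](CC)(CC)CC | intermediate
21 | 2,5-dimethoxybenzaldehyde | COc1ccc(OC)c(C=O)c1 | starting material
22 | (1E,6E)-1-(2,5-dimethoxyphenyl)-7-methyl-9-[(2S,3R)-3-methyl-3-(2-DecOSi-ethyl)oxiran-2-yl]nona-1,6-dien-3-one | COc4ccc(OC)c(/C=C/C(=O)CC/C=C(C)/CC[C@@H]1O[C@]1(C)CC[C@@H]2[C@@]3(C)CCCC(C)(C)[C@@H]3CC[C@]2(C)O[Si](CC)(CC)CC)c4 | intermediate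
23 | Z-enol tert-butyldimethylsilyl ether of the 11-dihydro ketone (key-step precursor) | COc1ccc(OC)cc1C/C=C(O[Si](C)(C)C(C)(C)C)/CC/C=C(C)/CC[C@@H]2O[C@]2(C)CC[C@@H]3[C@@]4(C)CCCC(C)(C)[C@@H]4CC[C@]3(C)O[Si](CC)(CC)CC | intermediate
24 | left trans-decalin ketol: 3β-OH, 4α-CH3, 4β-(2-DecOSi-ethyl), 5α-H, 8-oxo, 9β-(2,5-dimethoxybenzyl), 10β-CH3 | O=C1CC[C@H]2[C@@](C)(CC[C@@H]3[C@@]4(C)CCCC(C)(C)[C@@H]4CC[C@]3(C)O[Si](CC)(CC)CC)[C@@H](O)CC[C@]2(C)[C@H]1Cc1cc(OC)ccc1OC | intermediate
25 | 3β-O-phenoxythiocarbonyl derivative of 24 | O=C1CC[C@H]2[C@@](C)(CC[C@@H]3[C@@]4(C)CCCC(C)(C)[C@@H]4CC[C@]3(C)O[Si](CC)(CC)CC)[C@@H](OC(=S)Oc5ccccc5)CC[C@]2(C)[C@H]1Cc1cc(OC)ccc1OC | intermediate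
26 | 3-deoxy 8-ketone | O=C1CC[C@H]2[C@@](C)(CC[C@@H]3[C@@]4(C)CCCC(C)(C)[C@@H]4CC[C@]3(C)O[Si](CC)(CC)CC)CCC[C@]2(C)[C@H]1Cc1cc(OC)ccc1OC | intermediate
27 | potassium Δ7-enolate of 26 | [K+].[O-]C1=CC[C@H]2[C@@](C)(CC[C@@H]3[C@@]4(C)CCCC(C)(C)[C@@H]4CC[C@]3(C)O[Si](CC)(CC)CC)CCC[C@]2(C)[C@H]1Cc1cc(OC)ccc1OC | intermediate
28 | C7=C8 enol triflate | O=S(=O)(OC1=CC[C@H]2[C@@](C)(CC[C@@H]3[C@@]4(C)CCCC(C)(C)[C@@H]4CC[C@]3(C)O[Si](CC)(CC)CC)CCC[C@]2(C)[C@H]1Cc1cc(OC)ccc1OC)C(F)(F)F | intermediate
29 | 8-methyl-7-ene, 8'-O-triethylsilyl, dimethyl ether | CC1=CC[C@H]2[C@@](C)(CC[C@@H]3[C@@]4(C)CCCC(C)(C)[C@@H]4CC[C@]3(C)O[Si](CC)(CC)CC)CCC[C@]2(C)[C@H]1Cc1cc(OC)ccc1OC | intermediate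
30 | 8-methyl-7-ene, free 8'-alcohol, dimethyl ether | CC1=CC[C@H]2[C@@](C)(CC[C@@H]3[C@@]4(C)CCCC(C)(C)[C@@H]4CC[C@]3(C)O)CCC[C@]2(C)[C@H]1Cc1cc(OC)ccc1OC | intermediate
31 | 2-substituted 1,4-benzoquinone | CC1=CC[C@H]2[C@@](C)(CC[C@@H]3[C@@]4(C)CCCC(C)(C)[C@@H]4CC[C@]3(C)O)CCC[C@]2(C)[C@H]1CC1=CC(=O)C=CC1=O | intermediate
32 | hydroquinone | CC1=CC[C@H]2[C@@](C)(CC[C@@H]3[C@@]4(C)CCCC(C)(C)[C@@H]4CC[C@]3(C)O)CCC[C@]2(C)[C@H]1Cc1cc(O)ccc1O | intermediate
33 | CNP0471499.2, hydroquinone bis(hydrogen sulfate) | CC1=CC[C@H]2[C@@](C)(CC[C@@H]3[C@@]4(C)CCCC(C)(C)[C@@H]4CC[C@]3(C)O)CCC[C@]2(C)[C@H]1Cc1cc(OS(=O)(=O)O)ccc1OS(=O)(=O)O | target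

## Step count and least certain steps

Total: 22 steps. Longest linear sequence: 19 steps (steps 1–4 and 8–22, from 1).

**Step 15 (key step).** Several processes can divert the cascade:
- the 8'-silyloxy oxygen may capture the activated oxirane at C4 in a six-membered closure;
- a 1,2-hydride shift may convert the opened oxirane into a C3 ketone;
- the cascade may stop after ring A, with proton loss from C10, because the enol silane carbon bearing the arylmethyl group is a hindered terminator;
- the enol silane may be protodesilylated before it cyclises, or the silyl group may move to the C3 oxygen.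

The fallback keeps the oxirane logic but changes the terminator and brings in the arene afterwards; it sets out from 17 and returns at 24. Alkylation of the dianion of allyl acetoacetate with 17 would give the allyl β-keto ester F1. SnCl4 in CH2Cl2 at −78 °C would cyclise it, with the β-keto ester as the less hindered terminating nucleophile and the same anti opening and chair–chair fold, to the bicyclic hydroxy β-keto ester F2. C-Alkylation of F2 with 2,5-dimethoxybenzyl bromide (K2CO3, acetone) would give the C9-quaternary keto ester F3, whose C9 configuration is of no consequence. Palladium-catalysed deallylation–decarboxylation (Pd(OAc)2, PPh3, HCO2H, Et3N) with equilibration at C9 would give 24.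

**Step 9.** Facial selectivity of the dioxirane may be insufficient on a Z-trisubstituted alkene whose larger C4 substituent lies cis to the chain, and oxidation at C5=C10 may begin if conversion is forced. The fallback uses hydroxyl-directed epoxidation of a neryl-type alcohol; it sets out from 6 and returns at 15.
- Borate 12, made from 6 as in step 8, would be coupled with (Z)-3-iodobut-2-en-1-ol (OC/C=C(C)\I) to give the Z-allylic alcohol F4.
- Sharpless asymmetric epoxidation (Ti(OiPr)4, L-(+)-diethyl tartrate, tBuOOH, 4 Å sieves, −20 °C), in the sense established for nerol, would give the (2S,3R)-epoxy alcohol F5.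
- I2/PPh3/imidazole would give the epoxy iodide F6.
- Alkylation of the dianion of methyl acetoacetate with F6 would give the β-keto ester F7.
- NaH and ClP(O)(OEt)2 would give the Z-enol phosphate F8.
- Me2CuLi at low temperature would replace the phosphate by methyl with retention and give the E-enoate F9.
- iBu2AlH at −78 °C would give 15.

**Step 8.** Zerovalent palladium may ionise the allylic acetate once the vinyl iodide is consumed, and the alkyllithium may be lost by protonation or silyl migration before boron capture. The fallback removes the ester from the palladium step; it sets out from 10 and returns at 13. Methanolysis of 10 (K2CO3, MeOH) would give the free iodo dienol F10. Its coupling with borate 12 under the conditions of step 8 would give the dienol F11, since free allylic alcohols do not ionise. Acetylation (Ac2O, pyridine) would give 13.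

**Step 14.** The silane may add 1,2, the Z selectivity of the enol silane may erode, or silyl electrophiles may open the oxirane. The fallback builds the enol silane from an acylsilane; it sets out from 17 and returns at 23. Alkylation of the lithium enolate of acetyl(tert-butyl)dimethylsilane with 17 would give the acylsilane F12. Addition of α-lithiated 2-(2,5-dimethoxyphenyl)ethyl phenyl sulfone, Brook rearrangement and loss of sulfinate would give 23 with the double bond fixed at C8=C9; its geometry would have to be checked.

## Further compounds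

F1 | step 15 | allyl (6E)-7-methyl-9-[(2S,3R)-3-methyl-3-(2-DecOSi-ethyl)oxiran-2-yl]-3-oxonon-6-enoate | C=CCOC(=O)CC(=O)CC/C=C(C)/CC[C@@H]1O[C@]1(C)CC[C@@H]2[C@@]3(C)CCCC(C)(C)[C@@H]3CC[C@]2(C)O[Si](CC)(CC)CC
F2 | step 15 | bicyclic 3β-hydroxy-8-oxo 9β-allyl ester (4α-CH3, 4β-(2-DecOSi-ethyl), 5α-H, 10β-CH3) | O=C1CC[C@H]2[C@@](C)(CC[C@@H]3[C@@]4(C)CCCC(C)(C)[C@@H]4CC[C@]3(C)O[Si](CC)(CC)CC)[C@@H](O)CC[C@]2(C)[C@H]1C(=O)OCC=C
F3 | step 15 | 9-(2,5-dimethoxybenzyl) derivative of F2 (arylmethyl drawn α) | O=C1CC[C@H]2[C@@](C)(CC[C@@H]3[C@@]4(C)CCCC(C)(C)[C@@H]4CC[C@]3(C)O[Si](CC)(CC)CC)[C@@H](O)CC[C@]2(C)[C@@]1(Cc5cc(OC)ccc5OC)C(=O)OCC=C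
F4 | step 9 | (2Z)-3-methyl-5-DecOSi-pent-2-en-1-ol | OC/C=C(C)\CC[C@@H]1[C@@]2(C)CCCC(C)(C)[C@@H]2CC[C@]1(C)O[Si](CC)(CC)CC
F5 | step 9 | [(2S,3R)-3-methyl-3-(2-DecOSi-ethyl)oxiran-2-yl]methanol | OC[C@@H]1O[C@]1(C)CC[C@@H]2[C@@]3(C)CCCC(C)(C)[C@@H]3CC[C@]2(C)O[Si](CC)(CC)CC
F6 | step 9 | (2R,3R)-2-(iodomethyl)-3-methyl-3-(2-DecOSi-ethyl)oxirane | IC[C@@H]1O[C@]1(C)CC[C@@H]2[C@@]3(C)CCCC(C)(C)[C@@H]3CC[C@]2(C)O[Si](CC)(CC)CC
F7 | step 9 | methyl 5-[(2S,3R)-3-methyl-3-(2-DecOSi-ethyl)oxiran-2-yl]-3-oxopentanoate | COC(=O)CC(=O)CC[C@@H]1O[C@]1(C)CC[C@@H]2[C@@]3(C)CCCC(C)(C)[C@@H]3CC[C@]2(C)O[Si](CC)(CC)CC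
F8 | step 9 | Z-enol diethyl phosphate of F7 | COC(=O)/C=C(OP(=O)(OCC)OCC)/CC[C@@H]1O[C@]1(C)CC[C@@H]2[C@@]3(C)CCCC(C)(C)[C@@H]3CC[C@]2(C)O[Si](CC)(CC)CC
F9 | step 9 | methyl (2E)-3-methyl-5-[(2S,3R)-3-methyl-3-(2-DecOSi-ethyl)oxiran-2-yl]pent-2-enoate | COC(=O)/C=C(C)/CC[C@@H]1O[C@]1(C)CC[C@@H]2[C@@]3(C)CCCC(C)(C)[C@@H]3CC[C@]2(C)O[Si](CC)(CC)CC
F10 | step 8 | (2E,6Z)-7-iodo-3-methylocta-2,6-dien-1-ol | OC/C=C(C)/CC/C=C(C)\I
F11 | step 8 | (2E,6Z)-3,7-dimethyl-9-DecOSi-nona-2,6-dien-1-ol | OC/C=C(C)/CC/C=C(C)\CC[C@@H]1[C@@]2(C)CCCC(C)(C)[C@@H]2CC[C@]1(C)O[Si](CC)(CC)CC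
F12 | step 14 | (4E)-1-[tert-butyl(dimethyl)silyl]-5-methyl-7-[(2S,3R)-3-methyl-3-(2-DecOSi-ethyl)oxiran-2-yl]hept-4-en-1-one | CC(C)(C)[Si](C)(C)C(=O)CC/C=C(C)/CC[C@@H]1O[C@]1(C)CC[C@@H]2[C@@]3(C)CCCC(C)(C)[C@@H]3CC[C@]2(C)O[Si](CC)(CC)CC
A1 | alternative 1 | bicyclic Δ5-7-ketone with axial C4 nitrile | O=C1C=C2[C@@](C)(C#N)CCC[C@]2(C)CC1
A2 | alternative 1 | 3-(1-cyanoethyl)-4-(3-iodopropyl)-4-methylcyclohex-2-enone | O=C1C=C(C(C)C#N)[C@](C)(CCCI)CC1
A3 | alternative 2 | 2-terpenyl-4-methoxyphenol | CC1=CC[C@H]2[C@@](C)(CC[C@@H]3[C@@]4(C)CCCC(C)(C)[C@@H]4CC[C@]3(C)O)CCC[C@]2(C)[C@H]1Cc1cc(OC)ccc1O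
A4 | alternative 2 | 9β-propargyl bis-decalin alkyne | CC1=CC[C@H]2[C@@](C)(CC[C@@H]3[C@@]4(C)CCCC(C)(C)[C@@H]4CC[C@]3(C)O)CCC[C@]2(C)[C@H]1CC#C
A5 | alternative 2 | pentacarbonyl[methoxy(vinyl)carbene]chromium, Cr(CO)5[C(OMe)CH=CH2] | COC(C=C)=[Cr](=C=O)(=C=O)(=C=O)(=C=O)=C=O
A6 | alternative 3 | bis-decalin 3'-hydroxy-8'-ketone | CC1=CC[C@H]2[C@@](C)(CC[C@@H]3[C@@]4(C)CC[C@H](O)C(C)(C)[C@@H]4CCC3=O)CCC[C@]2(C)[C@H]1Cc1cc(OC)ccc1OC
A7 | alternative 3 | terminal (S)-epoxy diene Z-enol silane on the left decalin | CC1=CC[C@H]2[C@@](C)(CC/C=C(O[Si](C)(C)C(C)(C)C)/CC/C=C(C)/CC[C@@H]3OC3(C)C)CCC[C@]2(C)[C@H]1Cc1cc(OC)ccc1OC
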